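**Plan**

- The coumarin is cut at the lactone C2–O1 bond and the C3=C4 double bond (Perkin-type condensation). This gives a ring A salicylaldehyde and 2,4-diacetoxyphenylacetic acid, which carries ring C.
- Ring A is cut at C8a–C4a and C5–C6, with C8a–C8 reclosing. Its five substituents make this possible: oxygen at C8a, C5 and C7 in a 1,3,5 array and the quaternary 1,1-dimethylallyl group at C8 between two of them. These map onto a ketene carbonyl (C8a), a 1-methoxyalkyne (C4a, C5) and a 4-substituted 3-silyloxycyclobutenone (C6, C7, C8).
- The cyclobutenone is cut into a tert-alkylketene and a silyl ynol ether ([2+2]).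
- Forward: four-membered ring, then ring A by benzannulation, then C4 is raised to the aldehyde and the pyranone ring B is closed with ring C attached; two deprotections finish.
- Stereochemistry: the target has no stereocentre. The single stereocentre of the cyclobutenone is made racemic and disappears on aromatisation.

Key step: step 7

Remark: all chiral intermediates (9, 15, 17) are racemic and transient, so no stereocontrol is planned.

**Step 1**
Reactants: 1 methyl 3,3-dimethylpent-4-enoate
Product: 2 3,3-dimethylpent-4-enoic acid
Conditions: LiOH·H2O, THF/H2O, rt; then 1 M HCl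
Reagents that add atoms: lithium hydroxide, [Li+].[OH-]
Why: Saponification (acyl-oxygen ester hydrolysis) of a simple methyl ester; the isolated alkene is inert to aqueous LiOH.

**Step 2**
Reactants: 2 3,3-dimethylpent-4-enoic acid
Product: 3 3,3-dimethylpent-4-enoyl chloride
Conditions: (COCl)2, DMF (cat.), CH2Cl2, 0 °C to rt; used crude
Reagents that add atoms: oxalyl chloride, ClC(=O)C(=O)Cl
Why: Vilsmeier-catalysed acid chloride formation gives only gaseous by-products, so the volatile acyl chloride can be carried on without purification.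

**Step 3**
Reactants: 4 ethyne
Product: 7 (triisopropylsilyloxy)ethyne, via monolithium acetylide 5 (not isolated), via lithium ethynolate 6 (not isolated)
Conditions: HC≡CH (excess), n-BuLi, THF, −78 °C; LiOOt-Bu (from t-BuOOH and n-BuLi, THF, −78 °C), −78 to −20 °C; TIPSOTf, −78 to 0 °C; H2O
Reagents that add atoms: tert-butyl hydroperoxide, CC(C)(C)OO; triisopropylsilyl triflate, CC(C)[Si](C(C)C)(C(C)C)OS(=O)(=O)C(F)(F)F
Why: Oxygen transfer from LiOOt-Bu to a lithium acetylide (acetylide-to-ynolate oxidation) should give the ynolate, and the bulky, hard TIPSOTf should silylate it on oxygen to give the silyl ynol ether.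

**Step 4**
Reactants: 3 3,3-dimethylpent-4-enoyl chloride; 7 (triisopropylsilyloxy)ethyne
Product: 9 rac-4-(2-methylbut-3-en-2-yl)-3-(triisopropylsilyloxy)cyclobut-2-en-1-one, via (2-methylbut-3-en-2-yl)ketene 8 (not isolated)
Conditions: Et3N, 7 (1.5 equiv), Et2O, rt to 35 °C, slow addition of 3
Reagents that add atoms: none
Why: Dehydrochlorination gives the tert-alkylketene, which should undergo the ketene–ynol ether [2+2] cycloaddition with the nucleophilic CH terminus of 7 bonding to the ketene carbonyl carbon; the C4 stereocentre forms racemic and is erased in step 7.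

**Step 5**
Reactants: 10 2-chloro-1,1-dimethoxyethane
Product: 12 3-methoxyprop-2-yn-1-ol, via lithium methoxyacetylide 11 (not isolated)
Conditions: LiNEt2 (3.1 equiv, from n-BuLi and Et2NH), THF, 0 °C; (CH2O)n, 0 °C to rt; H2O
Reagents that add atoms: formaldehyde (as paraformaldehyde), C=O
Why: Two base-induced eliminations (methanol, then HCl) and a deprotonation convert the chloroacetal into the alkoxyacetylide, a standard entry to ynol ethers, and the acetylide adds to formaldehyde by 1,2-addition.

**Step 6**
Reactants: 12 3-methoxyprop-2-yn-1-ol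
Product: 13 tert-butyl(3-methoxyprop-2-ynyloxy)dimethylsilane
Conditions: TBSCl, imidazole, DMF, 0 °C to rt
Reagents that add atoms: tert-butyldimethylsilyl chloride, CC(C)(C)[Si](C)(C)Cl
Why: Imidazole-promoted silylation of a primary alcohol; the basic medium keeps the acid-labile ynol ether intact.

**Step 7**
Reactants: 9 rac-4-(2-methylbut-3-en-2-yl)-3-(triisopropylsilyloxy)cyclobut-2-en-1-one; 13 tert-butyl(3-methoxyprop-2-ynyloxy)dimethylsilane
Product: 18 2-(tert-butyldimethylsilyloxymethyl)-3-methoxy-6-(2-methylbut-3-en-2-yl)-5-(triisopropylsilyloxy)phenol, via vinylketene 14 (not isolated), via vinylcyclobutenone 15 (not isolated), via dienylketene 16 (not isolated), via cyclohexadienone 17 (not isolated)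
Conditions: 13 (1.5 equiv), toluene, 80 °C then 110 °C, sealed tube, argon
Reagents that add atoms: none
Why: Heating should open 9 by conrotatory 4π-electrocyclic cleavage of C1–C4 to vinylketene 14 with the tert-alkyl group turning outward; the ynol ether then adds to the ketene in a [2+2] step, its CH2OTBS-bearing carbon bonding to the ketene carbonyl carbon (C8a–C4a) and its methoxy carbon to the ketene α-carbon (C5–C6), giving 4-vinylcyclobutenone 15. A second 4π opening gives dienylketene 16, and ring A closes by disrotatory 6π-electrocyclisation between the ketene carbon and the diene terminus (C8a–C8) to cyclohexadienone 17, which tautomerises to phenol 18 by loss of the former cyclobutenone C4 hydrogen. The closest known reaction type is the Danheiser benzannulation of cyclobutenones with alkoxy- and silyloxyalkynes. No stereocentre is created, and the racemic centre of 9 becomes aromatic C8. The step needs regiocontrol in the ketene–alkyne [2+2], secured by the polarisation of the ynol ether (nucleophilic at the carbon remote from oxygen), which places the methoxy group meta to the new hydroxyl. It also needs chemoselectivity for the ynol ether over the pendant vinyl group, secured by the far higher nucleophilicity of the ynol ether and by the outward position of the tert-alkyl group, which keeps that alkene away from the ketene.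

**Step 8**
Reactants: 18 2-(tert-butyldimethylsilyloxymethyl)-3-methoxy-6-(2-methylbut-3-en-2-yl)-5-(triisopropylsilyloxy)phenol
Product: 19 2-(hydroxymethyl)-3-methoxy-6-(2-methylbut-3-en-2-yl)-5-(triisopropylsilyloxy)phenol
Conditions: HF·pyridine, pyridine, THF, 0 °C; used directly
Reagents that add atoms: none
Why: Buffered acidic fluoride (selective desilylation) should cleave the unhindered primary alkyl TBS ether much faster than the aryl TIPS ether shielded by the neighbouring quaternary carbon, while the pyridine buffer suppresses ionisation of the electron-rich benzylic C–O bond.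

**Step 9**
Reactants: 19 2-(hydroxymethyl)-3-methoxy-6-(2-methylbut-3-en-2-yl)-5-(triisopropylsilyloxy)phenol
Product: 20 2-hydroxy-6-methoxy-3-(2-methylbut-3-en-2-yl)-4-(triisopropylsilyloxy)benzaldehyde
Conditions: MnO2 (activated, excess), CH2Cl2, rt
Reagents that add atoms: none
Why: Heterogeneous MnO2 oxidation is selective for benzylic alcohols and should leave the phenol, silyl ether and terminal alkene untouched; the salicylaldehyde is stabilised by its internal hydrogen bond.

**Step 10**
Reactants: 21 2,4-dihydroxyphenylacetic acid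
Product: 22 2,4-diacetoxyphenylacetic acid
Conditions: Ac2O, 2 M aq NaOH, 0 °C; then 2 M HCl
Reagents that add atoms: acetic anhydride, CC(=O)OC(C)=O
Why: Schotten–Baumann acetylation in water acylates both phenoxides while any mixed anhydride of the carboxylate is hydrolysed back, which blocks the ortho-hydroxyl from lactonising to a benzofuranone in step 11.

**Step 11**
Reactants: 20 2-hydroxy-6-methoxy-3-(2-methylbut-3-en-2-yl)-4-(triisopropylsilyloxy)benzaldehyde; 22 2,4-diacetoxyphenylacetic acid
Product: 23 3-(2,4-diacetoxyphenyl)-5-methoxy-8-(2-methylbut-3-en-2-yl)-7-(triisopropylsilyloxy)chromen-2-one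
Conditions: 22 (1.3 equiv), Ac2O, Et3N, 110 °C
Reagents that add atoms: none
Why: Perkin–Oglialoro condensation: the mixed anhydride of the arylacetic acid enolises, condenses with the aldehyde, and acyl transfer to the single free ortho-hydroxyl with loss of water closes the pyranone ring B as the 3-arylcoumarin, without any new stereocentre.

**Step 12**
Reactants: 23 3-(2,4-diacetoxyphenyl)-5-methoxy-8-(2-methylbut-3-en-2-yl)-7-(triisopropylsilyloxy)chromen-2-one
Product: 24 3-(2,4-dihydroxyphenyl)-5-methoxy-8-(2-methylbut-3-en-2-yl)-7-(triisopropylsilyloxy)chromen-2-one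
Conditions: NH3 (7 M in MeOH), 0 °C to rt
Reagents that add atoms: none
Why: Ammonolysis of aryl acetates is fast at or below room temperature, whereas the conjugated lactone and the hindered aryl TIPS ether should not be attacked.

**Step 13**
Reactants: 24 3-(2,4-dihydroxyphenyl)-5-methoxy-8-(2-methylbut-3-en-2-yl)-7-(triisopropylsilyloxy)chromen-2-one
Product: 25 3-(2,4-dihydroxyphenyl)-7-hydroxy-5-methoxy-8-(2-methylbut-3-en-2-yl)chromen-2-one
Conditions: TBAF, AcOH (1:1), THF, 0 °C to rt
Reagents that add atoms: none
Why: Fluoride-induced cleavage of the aryl silyl ether under acetic acid buffering frees the C7 phenol without strong acid, which would cyclise it onto the neighbouring 1,1-dimethylallyl group.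

**Compound list**

1 | methyl 3,3-dimethylpent-4-enoate | COC(=O)CC(C)(C)C=C | starting material
2 | 3,3-dimethylpent-4-enoic acid | OC(=O)CC(C)(C)C=C | intermediate
3 | 3,3-dimethylpent-4-enoyl chloride | ClC(=O)CC(C)(C)C=C | intermediate
4 | ethyne | C#C | starting material
5 | monolithium acetylide (LiC≡CH) | [Li]C#C | intermediate (not isolated)
6 | lithium ethynolate (LiOC≡CH) | [Li]OC#C | intermediate (not isolated)
7 | (triisopropylsilyloxy)ethyne | C#CO[Si](C(C)C)(C(C)C)C(C)C | intermediate
8 | (2-methylbut-3-en-2-yl)ketene (3,3-dimethylpenta-1,4-dien-1-one) | O=C=CC(C)(C)C=C | intermediate (not isolated)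
9 | rac-4-(2-methylbut-3-en-2-yl)-3-(triisopropylsilyloxy)cyclobut-2-en-1-one | C=CC(C)(C)C1C(O[Si](C(C)C)(C(C)C)C(C)C)=CC1=O | intermediate
10 | 2-chloro-1,1-dimethoxyethane | COC(CCl)OC | starting material
11 | lithium methoxyacetylide (LiC≡COMe) | [Li]C#COC | intermediate (not isolated)
12 | 3-methoxyprop-2-yn-1-ol | COC#CCO | intermediate
13 | tert-butyl(3-methoxyprop-2-ynyloxy)dimethylsilane | COC#CCO[Si](C)(C)C(C)(C)C | intermediate
14 | (3Z)-5,5-dimethyl-3-(triisopropylsilyloxy)hepta-1,3,6-trien-1-one (vinylketene) | O=C=C/C(O[Si](C(C)C)(C(C)C)C(C)C)=C/C(C)(C)C=C | intermediate (not isolated)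
15 | rac-2-(tert-butyldimethylsilyloxymethyl)-4-[(1Z)-3,3-dimethyl-1-(triisopropylsilyloxy)penta-1,4-dien-1-yl]-3-methoxycyclobut-2-en-1-one (vinylcyclobutenone) | O=C1C(CO[Si](C)(C)C(C)(C)C)=C(OC)C1/C(O[Si](C(C)C)(C(C)C)C(C)C)=C/C(C)(C)C=C | intermediate (not isolated)
16 | (3E,5Z)-2-(tert-butyldimethylsilyloxymethyl)-3-methoxy-7,7-dimethyl-5-(triisopropylsilyloxy)nona-1,3,5,8-tetraen-1-one (dienylketene) | O=C=C(CO[Si](C)(C)C(C)(C)C)/C(OC)=C\C(O[Si](C(C)C)(C(C)C)C(C)C)=C\C(C)(C)C=C | intermediate (not isolated)
17 | rac-2-(tert-butyldimethylsilyloxymethyl)-3-methoxy-6-(2-methylbut-3-en-2-yl)-5-(triisopropylsilyloxy)cyclohexa-2,4-dien-1-one (cyclohexadienone) | O=C1C(CO[Si](C)(C)C(C)(C)C)=C(OC)C=C(O[Si](C(C)C)(C(C)C)C(C)C)C1C(C)(C)C=C | intermediate (not isolated)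
18 | 2-(tert-butyldimethylsilyloxymethyl)-3-methoxy-6-(2-methylbut-3-en-2-yl)-5-(triisopropylsilyloxy)phenol | C=CC(C)(C)c1c(O)c(CO[Si](C)(C)C(C)(C)C)c(OC)cc1O[Si](C(C)C)(C(C)C)C(C)C | intermediate
19 | 2-(hydroxymethyl)-3-methoxy-6-(2-methylbut-3-en-2-yl)-5-(triisopropylsilyloxy)phenol | C=CC(C)(C)c1c(O)c(CO)c(OC)cc1O[Si](C(C)C)(C(C)C)C(C)C | intermediate
20 | 2-hydroxy-6-methoxy-3-(2-methylbut-3-en-2-yl)-4-(triisopropylsilyloxy)benzaldehyde | C=CC(C)(C)c1c(O)c(C=O)c(OC)cc1O[Si](C(C)C)(C(C)C)C(C)C | intermediate
21 | 2,4-dihydroxyphenylacetic acid | O=C(O)Cc1ccc(O)cc1O | starting material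
22 | 2,4-diacetoxyphenylacetic acid | CC(=O)Oc1ccc(CC(=O)O)c(OC(C)=O)c1 | intermediate
23 | 3-(2,4-diacetoxyphenyl)-5-methoxy-8-(2-methylbut-3-en-2-yl)-7-(triisopropylsilyloxy)chromen-2-one | C=CC(C)(C)c1c(O[Si](C(C)C)(C(C)C)C(C)C)cc(OC)c2cc(-c3ccc(OC(C)=O)cc3OC(C)=O)c(=O)oc12 | intermediate
24 | 3-(2,4-dihydroxyphenyl)-5-methoxy-8-(2-methylbut-3-en-2-yl)-7-(triisopropylsilyloxy)chromen-2-one | C=CC(C)(C)c1c(O[Si](C(C)C)(C(C)C)C(C)C)cc(OC)c2cc(-c3ccc(O)cc3O)c(=O)oc12 | intermediate
25 | 3-(2,4-dihydroxyphenyl)-7-hydroxy-5-methoxy-8-(2-methylbut-3-en-2-yl)chromen-2-one (CID10090416) | C=CC(C)(C)c1c(O)cc(OC)c2cc(-c3ccc(O)cc3O)c(=O)oc12 | target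

**Step count and risks**

Total step count: 13. Longest linear sequence: 9 steps (1, 2, 4, 7, 8, 9, 11, 12, 13, from ester 1).

Steps most likely to fail:

Step 7. The bimolecular [2+2] capture of vinylketene 14 by an internal, propargylically oxygenated ynol ether may be slower than decay of the vinylketene (dimerisation, reclosure, silyl loss). The quaternary group next to the silyloxy carbon makes this more likely, and this cyclobutenone–alkyne pairing is untested. The fallback sets out from cyclobutenone 9 and acetylide 11 of step 5. Protonation of 11 with water and distillation into cold toluene gives methoxyethyne F1, the least hindered and most reactive ynol ether class for this annulation. Heating 9 with F1 in toluene at 80 °C in a sealed tube should give 5-methoxy-2-(2-methylbut-3-en-2-yl)-3-(triisopropylsilyloxy)phenol F2 by the same pericyclic sequence. The C4 carbon is then introduced by magnesium-mediated ortho-formylation (MgCl2, Et3N, paraformaldehyde, MeCN, reflux), which can only occur at the one free ortho position. The route is rejoined at aldehyde 20, and steps 8 and 9 are then no longer needed.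

Step 3. Monolithium acetylide may disproportionate to Li2C2 during the warming needed for oxygen transfer, and the parent ynolate may silylate on carbon or the product may isomerise by 1,3-silyl shift to the silylketene. The fallback sets out from acid chloride 3. Ketene 8, generated with Et3N in Et2O, is trapped by commercial ethoxyethyne in the classical [2+2] to give 3-ethoxy-4-(2-methylbut-3-en-2-yl)cyclobut-2-en-1-one F3. Hydrolysis of this vinylogous ester with cold dilute aqueous HCl in THF gives 2-(2-methylbut-3-en-2-yl)cyclobutane-1,3-dione F4. O-Silylation with TIPSOTf and Et3N in CH2Cl2 at −78 °C through the less substituted enolate (the unsubstituted CH2 is the more acidic and less hindered site) should give cyclobutenone 9, where the route is rejoined. A regioisomeric enol silane, if formed, would be removed by chromatography. Steps 3 and 4 are bypassed.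

Step 11. O-Acetylation of the hindered C8a hydroxyl by the excess anhydride may outrun acylation by the arylacetic mixed anhydride, so that the aldehyde condenses intermolecularly to an α-arylcinnamic acid of the wrong geometry for lactonisation; the aryl silyl ether may also be lost by acetolysis at 110 °C. The fallback sets out from acid 22 and aldehyde 20. Acid 22 is converted with oxalyl chloride and catalytic DMF into 2,4-diacetoxyphenylacetyl chloride F5. Acylation of the phenol of 20 (Et3N, DMAP, CH2Cl2, 0 °C) gives 2-formyl-3-methoxy-6-(2-methylbut-3-en-2-yl)-5-(triisopropylsilyloxy)phenyl (2,4-diacetoxyphenyl)acetate F6. DBU in MeCN at room temperature then effects the intramolecular aldol condensation and dehydration, which can only give the lactone geometry, and the route is rejoined at coumarin 23.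

**Further compounds**

F1 | step 7 | methoxyethyne | COC#C
F2 | step 7 | 5-methoxy-2-(2-methylbut-3-en-2-yl)-3-(triisopropylsilyloxy)phenol | C=CC(C)(C)c1c(O)cc(OC)cc1O[Si](C(C)C)(C(C)C)C(C)C
F3 | step 3 | rac-3-ethoxy-4-(2-methylbut-3-en-2-yl)cyclobut-2-en-1-one | C=CC(C)(C)C1C(OCC)=CC1=O
F4 | step 3 | 2-(2-methylbut-3-en-2-yl)cyclobutane-1,3-dione | C=CC(C)(C)C1C(=O)CC1=O
F5 | step 11 | 2,4-diacetoxyphenylacetyl chloride | CC(=O)Oc1ccc(CC(=O)Cl)c(OC(C)=O)c1
F6 | step 11 | 2-formyl-3-methoxy-6-(2-methylbut-3-en-2-yl)-5-(triisopropylsilyloxy)phenyl (2,4-diacetoxyphenyl)acetate | C=CC(C)(C)c1c(OC(=O)Cc2ccc(OC(C)=O)cc2OC(C)=O)c(C=O)c(OC)cc1O[Si](C(C)C)(C(C)C)C(C)C
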